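**Retrosynthetic overview**
- Last bond: the spiro C–O bond (chromanone O1 to the spiro carbon, which is C8 of the afzelechin ring A), formed by oxidative dearomatisation of the ring-A 5-phenol with para attack of an ortho-OH of the aroyl ring; this closes the chromanone ring and creates the dienone.
- Before that: the dihydrofuran ring, closed by C–O bond formation from the 7-OH to the benzylic carbon (stereoconvergent, aryl trans to aroyl).
- Key disconnection: the bond from chromanone C3 to the spiro carbon and the bond from the C4 ketone carbon to C4a, both made in one flask by adding two aryl-metals to the ketone and the ester carbonyl of one (R)-configured alpha-keto ester.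
- Enabling feature: chromanone C3 (tertiary carbinol) and C4 (ketone) form an alpha-ketol, i.e. a masked alpha-keto acid, and each is bonded to an aromatic carbon lying between two oxygens (C8 of the flavan ring A at the phenol level; C4a of the phloroglucinol ring), where aryl-metals are easily generated.
- Ring order: pyran ring of afzelechin (chiral pool), then the dihydrofuran ring (step 10), then the spiro chromanone ring (step 12).

Key step: step 9

Assumption: (+)-afzelechin is taken as purchasable chiral-pool material, and the enantiomer of ProPhenol that gives the R carbinol is used in step 4.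

**Step 1**
Reactants: 1 (+)-afzelechin
Product: 2 5,7,4'-tris-O-(methoxymethyl)afzelechin
Conditions: MOMCl (3.6 equiv), K2CO3, acetone, 0 °C to rt
Reagents that add atoms: chloromethyl methyl ether (MOMCl), COCCl
Why: Williamson-type O-alkylation of the three phenols under carbonate base should leave the much less acidic secondary 3-OH free and does not touch C2 or C3.

**Step 2**
Reactants: 2 5,7,4'-tris-O-(methoxymethyl)afzelechin
Product: 3 3-O-TBS-5,7,4'-tris-O-MOM-afzelechin
Conditions: TBSCl, imidazole, DMF, rt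
Reagents that add atoms: tert-butyldimethylsilyl chloride (TBSCl), CC(C)(C)[Si](C)(C)Cl
Why: Imidazole-mediated silylation of the secondary alcohol removes the only acidic proton before the organolithium chemistry.

**Step 3**
Reactants: 3 3-O-TBS-5,7,4'-tris-O-MOM-afzelechin
Product: 4 8-bromo-3-O-TBS-5,7,4'-tris-O-MOM-afzelechin
Conditions: NBS (1.0 equiv), CH2Cl2, −78 to −20 °C
Reagents that add atoms: N-bromosuccinimide (NBS), O=C1CCC(=O)N1Br
Why: Electrophilic aromatic bromination of 5,7-di-O-protected flavan-3-ols is expected at C8 (between the pyran oxygen and the 7-oxygen), ring B being far less activated.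

**Step 4**
Reactants: 5 4-(methoxymethoxy)benzaldehyde; 6 ethyl diazoacetate
Product: 7 ethyl (3R)-2-diazo-3-hydroxy-3-[4-(methoxymethoxy)phenyl]propanoate
Conditions: Bu2Mg (cat.), ProPhenol (cat., the antipode that furnishes (R)-7), cis-cyclopentane-1,2-diol (cat.), THF, −20 °C
Reagents that add atoms: none
Why: Catalytic asymmetric direct aldol addition of the nucleophilic diazo carbon to the aldehyde, with the chiral dinuclear magnesium catalyst selecting the aldehyde face to set the R carbinol that later relays chirality to the quaternary carbinol.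

**Step 5**
Reactants: 7 ethyl (3R)-2-diazo-3-hydroxy-3-[4-(methoxymethoxy)phenyl]propanoate
Product: 8 ethyl (3R)-2-diazo-3-(methoxymethoxy)-3-[4-(methoxymethoxy)phenyl]propanoate
Conditions: MOMCl, i-Pr2NEt, CH2Cl2, 0 °C to rt
Reagents that add atoms: chloromethyl methyl ether (MOMCl), COCCl
Why: Amine-mediated MOM ether formation leaves the diazo ester and the stereocenter untouched and installs the chelating ether needed in step 9.

**Step 6**
Reactants: 8 ethyl (3R)-2-diazo-3-(methoxymethoxy)-3-[4-(methoxymethoxy)phenyl]propanoate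
Product: 9 ethyl (3R)-3-(methoxymethoxy)-3-[4-(methoxymethoxy)phenyl]-2-oxopropanoate
Conditions: dimethyldioxirane (DMDO), acetone, 0 °C; used crude at once
Reagents that add atoms: dimethyldioxirane (DMDO), CC1(C)OO1
Why: Oxygen-atom transfer to the diazo carbon with loss of N2 gives the alpha-keto ester under neutral, base-free conditions, so the enolisable benzylic stereocenter should not epimerise.

**Step 7**
Reactants: 10 3,5-bis(benzyloxy)phenol
Product: 11 1,3,5-tris(benzyloxy)benzene
Conditions: BnBr, K2CO3, DMF, rt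
Reagents that add atoms: benzyl bromide, BrCc1ccccc1
Why: Williamson ether synthesis on the single free phenol gives the symmetrical triether.

**Step 8**
Reactants: 11 1,3,5-tris(benzyloxy)benzene
Product: 12 2-bromo-1,3,5-tris(benzyloxy)benzene
Conditions: NBS (1.0 equiv), MeCN, 0 °C
Reagents that add atoms: N-bromosuccinimide (NBS), O=C1CCC(=O)N1Br
Why: Electrophilic monobromination of the symmetrical triether, whose three ring CH positions are equivalent, can give only one regioisomer.

**Step 9**
Reactants: 4 8-bromo-3-O-TBS-5,7,4'-tris-O-MOM-afzelechin; 9 ethyl (3R)-3-(methoxymethoxy)-3-[4-(methoxymethoxy)phenyl]-2-oxopropanoate; 12 2-bromo-1,3,5-tris(benzyloxy)benzene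
Product: 17 (2R,3R)-2-hydroxy-3-(methoxymethoxy)-3-[4-(methoxymethoxy)phenyl]-2-[3-O-TBS-5,7,4'-tris-O-MOM-afzelechin-8-yl]-1-[2,4,6-tris(benzyloxy)phenyl]propan-1-one, via flavanyllithium 13 (not isolated), via flavanylmagnesium bromide 14 (not isolated), via bromomagnesium alkoxide 15 (not isolated), via tris(benzyloxy)phenyllithium 16 (not isolated)
Conditions: 4, n-BuLi, THF, −78 °C; MgBr2·OEt2; 9, −78 °C; then 16 (from 12, n-BuLi, THF, −78 °C; 2.5 equiv), −78 to −40 °C; aq NH4Cl
Reagents that add atoms: none
Why: Bromine–lithium exchange on 4 and transmetalation give aryl Grignard 14, which adds to the ketone carbonyl of 9 to form alkoxide 15 (bond from the future spiro carbon to the carbinol carbon); aryllithium 16 then acylates at the ester carbonyl with loss of ethoxide to form the aryl ketone (acyl–aryl bond). The closest known reaction types are chelation-controlled Grignard addition to alpha-alkoxy ketones and alpha-keto esters, and ketone synthesis from esters or lactones with ortho,ortho'-dialkoxy aryllithiums. No ring is closed in this step; it assembles all thirty carbon atoms of the target from three simple fragments and installs the alpha-ketol from which the dihydrofuran ring (step 10) and the spiro chromanone ring (step 12) are closed. The new tertiary carbinol stereocenter is controlled by a five-membered magnesium chelate between the ketone oxygen and the MOM ether oxygen of the adjacent R center, the aryl group entering from the face of the small hydrogen, anti to the 4-(methoxymethoxy)phenyl group. The step needs ketone-before-ester chemoselectivity, secured by the higher electrophilicity of the alpha-keto carbonyl at −78 °C and the order of addition, and single acylation, secured by the steric shielding of the bis-ortho-benzyloxy aryl ketone; regiochemistry on both arenes is fixed by the bromine positions.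

**Step 10**
Reactants: 17 (2R,3R)-2-hydroxy-3-(methoxymethoxy)-3-[4-(methoxymethoxy)phenyl]-2-[3-O-TBS-5,7,4'-tris-O-MOM-afzelechin-8-yl]-1-[2,4,6-tris(benzyloxy)phenyl]propan-1-one
Product: 19 tris-O-benzyl furanoflavan: afzelechin carrying on C7–C8 a fused (2R,3R)-3-hydroxy-2-(4-hydroxyphenyl)-3-[2,4,6-tris(benzyloxy)benzoyl]-2,3-dihydrofuran ring (furan O on C7 and furan C3 on C8), via heptaol 18 (not isolated)
Conditions: HCl (2 M), MeOH–THF, 40 °C
Reagents that add atoms: none
Why: Acidic methanolysis removes the five MOM ethers and the TBS ether, and the freed 4-hydroxybenzylic alcohol ionises (protonated para-quinone methide) and is captured by the neighbouring 7-OH in a reversible 5-exo-trig closure (the 5-OH cannot reach and the aroyl-ring oxygens are benzylated), which should deliver the thermodynamically preferred isomer with the aryl group trans to the aroyl group whatever the configuration of the ionising carbon.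

**Step 11**
Reactants: 19 tris-O-benzyl furanoflavan
Product: 20 furanoflavan hexaphenol-diol: as 19 with a 2,4,6-trihydroxybenzoyl group
Conditions: H2 (1 atm), 10% Pd/C, EtOAc–MeOH, rt
Reagents that add atoms: none
Why: Hydrogenolysis of the three aryl benzyl ethers under neutral conditions should spare the ketone, the tertiary alcohol and the cyclic benzylic ether bonds of the pyran and dihydrofuran rings.

**Step 12**
Reactants: 20 furanoflavan hexaphenol-diol
Product: 21 genkwanol C
Conditions: PhI(OAc)2 (1.0 equiv), (CF3)2CHOH–MeCN, −30 °C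
Reagents that add atoms: none
Why: Oxidative dearomatisation of the most electron-rich phenol (ring-A 5-OH) by PhI(OAc)2 gives a phenoxenium species that is attacked at the para carbon (C8) by an ortho-OH of the aroyl ring in a 6-exo-trig spiro-etherification (grisan-type phenol oxidative coupling), the spiro configuration being dictated by the adjacent quaternary carbinol because the aroyl group can deliver oxygen only to the face it occupies.

**Compound list**
1 | (+)-afzelechin, (2R,3S)-2-(4-hydroxyphenyl)chromane-3,5,7-triol | Oc1cc(O)c2C[C@H](O)[C@@H](c3ccc(O)cc3)Oc2c1 | starting material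
2 | 5,7,4'-tris-O-(methoxymethyl)afzelechin | COCOc1cc(OCOC)c2C[C@H](O)[C@@H](c3ccc(OCOC)cc3)Oc2c1 | intermediate
3 | 3-O-TBS-5,7,4'-tris-O-MOM-afzelechin | COCOc1cc(OCOC)c2C[C@H](O[Si](C)(C)C(C)(C)C)[C@@H](c3ccc(OCOC)cc3)Oc2c1 | intermediate
4 | 8-bromo-3-O-TBS-5,7,4'-tris-O-MOM-afzelechin | COCOc1cc(OCOC)c2C[C@H](O[Si](C)(C)C(C)(C)C)[C@@H](c3ccc(OCOC)cc3)Oc2c1Br | intermediate
5 | 4-(methoxymethoxy)benzaldehyde | COCOc1ccc(C=O)cc1 | starting material
6 | ethyl diazoacetate | CCOC(=O)C=[N+]=[N-] | starting material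
7 | ethyl (3R)-2-diazo-3-hydroxy-3-[4-(methoxymethoxy)phenyl]propanoate | CCOC(=O)C(=[N+]=[N-])[C@H](O)c1ccc(OCOC)cc1 | intermediate
8 | ethyl (3R)-2-diazo-3-(methoxymethoxy)-3-[4-(methoxymethoxy)phenyl]propanoate | CCOC(=O)C(=[N+]=[N-])[C@H](OCOC)c1ccc(OCOC)cc1 | intermediate
9 | ethyl (3R)-3-(methoxymethoxy)-3-[4-(methoxymethoxy)phenyl]-2-oxopropanoate | CCOC(=O)C(=O)[C@H](OCOC)c1ccc(OCOC)cc1 | intermediate
10 | 3,5-bis(benzyloxy)phenol | Oc1cc(OCc2ccccc2)cc(OCc2ccccc2)c1 | starting material
11 | 1,3,5-tris(benzyloxy)benzene | C(Oc1cc(OCc2ccccc2)cc(OCc2ccccc2)c1)c1ccccc1 | intermediate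
12 | 2-bromo-1,3,5-tris(benzyloxy)benzene | Brc1c(OCc2ccccc2)cc(OCc2ccccc2)cc1OCc1ccccc1 | intermediate
13 | flavanyllithium (8-lithio derivative of 3) | COCOc1cc(OCOC)c2C[C@H](O[Si](C)(C)C(C)(C)C)[C@@H](c3ccc(OCOC)cc3)Oc2c1[Li] | intermediate (not isolated)
14 | flavanylmagnesium bromide (8-bromomagnesio derivative of 3) | COCOc1cc(OCOC)c2C[C@H](O[Si](C)(C)C(C)(C)C)[C@@H](c3ccc(OCOC)cc3)Oc2c1[Mg]Br | intermediate (not isolated)
15 | bromomagnesium alkoxide of the ethyl (2R,3R)-2-hydroxy-2-(flavan-8-yl) ester | COCOc1cc(OCOC)c2C[C@H](O[Si](C)(C)C(C)(C)C)[C@@H](c3ccc(OCOC)cc3)Oc2c1[C@](O[Mg]Br)(C(=O)OCC)[C@H](OCOC)c1ccc(OCOC)cc1 | intermediate (not isolated)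
16 | 2,4,6-tris(benzyloxy)phenyllithium | [Li]c1c(OCc2ccccc2)cc(OCc2ccccc2)cc1OCc1ccccc1 | intermediate (not isolated)
17 | (2R,3R)-2-hydroxy-3-(methoxymethoxy)-3-[4-(methoxymethoxy)phenyl]-2-[3-O-TBS-5,7,4'-tris-O-MOM-afzelechin-8-yl]-1-[2,4,6-tris(benzyloxy)phenyl]propan-1-one | COCOc1cc(OCOC)c2C[C@H](O[Si](C)(C)C(C)(C)C)[C@@H](c3ccc(OCOC)cc3)Oc2c1[C@](O)(C(=O)c1c(OCc3ccccc3)cc(OCc3ccccc3)cc1OCc1ccccc1)[C@H](OCOC)c1ccc(OCOC)cc1 | intermediate
18 | heptaol: (2R,3R)-2-(afzelechin-8-yl)-2,3-dihydroxy-3-(4-hydroxyphenyl)-1-[2,4,6-tris(benzyloxy)phenyl]propan-1-one | Oc1cc(O)c2C[C@H](O)[C@@H](c3ccc(O)cc3)Oc2c1[C@](O)(C(=O)c1c(OCc3ccccc3)cc(OCc3ccccc3)cc1OCc1ccccc1)[C@H](O)c1ccc(O)cc1 | intermediate (not isolated)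
19 | tris-O-benzyl furanoflavan: afzelechin with a (2R,3R)-3-hydroxy-2-(4-hydroxyphenyl)-3-[2,4,6-tris(benzyloxy)benzoyl]-2,3-dihydrofuran ring fused at C7 (O) and C8 (C3) | Oc1cc2O[C@H](c3ccc(O)cc3)[C@@](O)(C(=O)c3c(OCc4ccccc4)cc(OCc4ccccc4)cc3OCc3ccccc3)c2c2c1C[C@H](O)[C@@H](c1ccc(O)cc1)O2 | intermediate
20 | furanoflavan hexaphenol-diol: as 19 with a 2,4,6-trihydroxybenzoyl group | Oc1cc2O[C@H](c3ccc(O)cc3)[C@@](O)(C(=O)c3c(O)cc(O)cc3O)c2c2c1C[C@H](O)[C@@H](c1ccc(O)cc1)O2 | intermediate
21 | genkwanol C | O=C1C=C2O[C@H](c3ccc(O)cc3)[C@@]3(O)C(=O)c4c(O)cc(O)cc4O[C@@]23C2=C1C[C@H](O)[C@@H](c1ccc(O)cc1)O2 | target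

**Totals**
Total step count: 12. Longest linear sequence: 7 steps (steps 1, 2, 3, 9, 10, 11, 12; the branch through steps 4, 5, 6 is equally long).

**Steps most likely to fail**

Step 9. The hindered aryllithium may acylate the congested ester alkoxide too slowly, so that enolisation of the keto ester or decomposition of the aryllithium competes. Fallback: set out from 4 and 9, stop after the Grignard addition and isolate the ethyl (2R,3R)-2-hydroxy ester F1. Reduce it with i-Bu2AlH at −78 °C to the alpha-hydroxy aldehyde F2. Add aryllithium 16 to this far less hindered carbonyl to give the diol F3 (mixture at the new secondary carbinol). Oxidise the secondary benzylic alcohol with Dess–Martin periodinane; this returns to the route at 17, the acyl–aryl bond now coming from an aldehyde addition and oxidation instead of an ester acylation.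

Step 10. The benzylic cation may be trapped by methanol, or close kinetically to the 2,3-cis isomer, instead of giving the trans dihydrofuran; a 1,2-aryl shift is a further drain. Fallback: set out from 17 and run the acidolysis at 0 °C so that it stops at the benzylic methyl ether F4 (mixture at the benzylic carbon, all MOM and TBS groups removed). Then change from cationic to anionic closure: K2CO3 or DBU in MeCN at 50 °C should expel methoxide to give the para-quinone methide, to which the 7-phenoxide adds reversibly in a 1,6-oxa-Michael reaction under thermodynamic control; this returns to the route at 19.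

Step 12. The oxidant may attack the two 4-hydroxyphenyl groups or over-oxidise the product, because all phenols are free. Fallback: set out from 19 and silylate the two unhindered 4-hydroxyphenyl groups with TBDPSCl and imidazole at −20 °C (the ortho-substituted 5-OH is expected to react last) to give the bis-silyl ether F5. Hydrogenolysis (H2, 10% Pd/C) then gives the trihydroxybenzoyl compound F6, in which only the ring-A phenol and the aroyl-ring phenols are free. PhI(OAc)2 should give the spirodienone bis-silyl ether F7. Bu4NF buffered with AcOH in THF at 0 °C then removes the silyl groups and returns to the route at 21.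

**Further compounds**
F1 | step 9 | ethyl (2R,3R)-2-hydroxy-3-(methoxymethoxy)-3-[4-(methoxymethoxy)phenyl]-2-[3-O-TBS-5,7,4'-tris-O-MOM-afzelechin-8-yl]propanoate | COCOc1cc(OCOC)c2C[C@H](O[Si](C)(C)C(C)(C)C)[C@@H](c3ccc(OCOC)cc3)Oc2c1[C@](O)(C(=O)OCC)[C@H](OCOC)c1ccc(OCOC)cc1
F2 | step 9 | (2R,3R)-2-hydroxy-3-(methoxymethoxy)-3-[4-(methoxymethoxy)phenyl]-2-[3-O-TBS-5,7,4'-tris-O-MOM-afzelechin-8-yl]propanal | COCOc1cc(OCOC)c2C[C@H](O[Si](C)(C)C(C)(C)C)[C@@H](c3ccc(OCOC)cc3)Oc2c1[C@](O)(C=O)[C@H](OCOC)c1ccc(OCOC)cc1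
F3 | step 9 | (2S,3R)-3-(methoxymethoxy)-3-[4-(methoxymethoxy)phenyl]-2-[3-O-TBS-5,7,4'-tris-O-MOM-afzelechin-8-yl]-1-[2,4,6-tris(benzyloxy)phenyl]propane-1,2-diol (C1 epimers) | COCOc1cc(OCOC)c2C[C@H](O[Si](C)(C)C(C)(C)C)[C@@H](c3ccc(OCOC)cc3)Oc2c1[C@](O)(C(O)c1c(OCc3ccccc3)cc(OCc3ccccc3)cc1OCc1ccccc1)[C@H](OCOC)c1ccc(OCOC)cc1
F4 | step 10 | (2R)-2-(afzelechin-8-yl)-2-hydroxy-3-(4-hydroxyphenyl)-3-methoxy-1-[2,4,6-tris(benzyloxy)phenyl]propan-1-one (C3 epimers) | Oc1cc(O)c2C[C@H](O)[C@@H](c3ccc(O)cc3)Oc2c1[C@](O)(C(=O)c1c(OCc3ccccc3)cc(OCc3ccccc3)cc1OCc1ccccc1)C(OC)c1ccc(O)cc1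
F5 | step 12 | bis-TBDPS ether of 19 (both 4-hydroxyphenyl groups silylated) | Oc1cc2O[C@H](c3ccc(O[Si](c4ccccc4)(c4ccccc4)C(C)(C)C)cc3)[C@@](O)(C(=O)c3c(OCc4ccccc4)cc(OCc4ccccc4)cc3OCc3ccccc3)c2c2c1C[C@H](O)[C@@H](c1ccc(O[Si](c3ccccc3)(c3ccccc3)C(C)(C)C)cc1)O2
F6 | step 12 | bis-TBDPS ether of 20 (2,4,6-trihydroxybenzoyl group free) | Oc1cc2O[C@H](c3ccc(O[Si](c4ccccc4)(c4ccccc4)C(C)(C)C)cc3)[C@@](O)(C(=O)c3c(O)cc(O)cc3O)c2c2c1C[C@H](O)[C@@H](c1ccc(O[Si](c3ccccc3)(c3ccccc3)C(C)(C)C)cc1)O2
F7 | step 12 | bis-TBDPS ether of genkwanol C (both 4-hydroxyphenyl groups silylated) | O=C1C=C2O[C@H](c3ccc(O[Si](c5ccccc5)(c5ccccc5)C(C)(C)C)cc3)[C@@]3(O)C(=O)c4c(O)cc(O)cc4O[C@@]23C2=C1C[C@H](O)[C@@H](c1ccc(O[Si](c3ccccc3)(c3ccccc3)C(C)(C)C)cc1)O2
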